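A small charge of free catalyst, 0.500 mM, went into this flask beside 0.40 mM of impurity, and that pair was what I watched first.

- spring: starting material 0.010 M; reagent 0.50 equiv; free catalyst 5 mol%; impurity 0.40 mM; temperature 90 °C; the very flask that is asked about, followed so far
- flask: starting material 0.010 M; reagent 0.500 equiv; free catalyst 5 mol%; impurity 0.40 mM; temperature 90 °C; time 12 h

spring run (percent of the starting material charged)

| time / min | target / % | starting material / % |
|---|---|---|
| 120 | 5.3 | 93.1 |
| 240 | 8.7 | 90.4 |
| 300 | 9.3 | 89.4 |
| 480 | 12.1 | 87.7 |

(standard deviation of a reading: 0.3 percentage points)

* target, in percent of the starting material first charged, at 12 h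
* the remedy with the largest gain of target, or "none" below 2 percentage points (ash / cedar / maple / elm / none)
* target present, in percent of the starting material first charged, after maple
* target present, in percent of the starting material first charged, after elm

- ash: at 12 h raise the temperature by 10 K, then wait 12 h
- cedar: change nothing and wait 12 h more
- maple: at 12 h add free catalyst, 100% of the amount charged, then wait 12 h
- elm: at 12 h add reagent, 100% of the amount charged, then wait 12 h

- what is added takes up no volume worth counting
- the analysis behind the earlier runs scatters by 0.3 percentage points, standard deviation
- the earlier runs do not show what temperature does; that part of a forecast is a guess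
- a reading or a percentage of target counts all its forms, free or not

Was the reagent slowing the target? In the spring run at 480 min the target stood at 12.1%, which, at one reagent per target, had used 24.2% of the reagent, so I looked to the catalyst. The target gained 8.7% in the first 240 min but 3.4 percentage points in the next stretch of equal length. If each stretch shrinks the gap to the end by the same factor, those gains give a plateau, read from the readings, of 14.3%, and 13.4% at 12 h.

How much catalyst made that target? I supposed that the impurity took catalyst one for one. It was less than the catalyst, so 0.100 mM stayed working. I carried 14.3 as the turnover number, the target made per catalyst that escaped the impurity.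

What then pays at 12 h? Waiting or adding reagent should stay near the plateau, since neither brings working catalyst, and temperature remained a guess. I took the impurity as bound by then, so the catalyst added in maple would carry 71.4% of the starting material in turnovers. At one reagent per target the reagent charge sets a ceiling of 50.0% of target, and 71.4% on top of 13.4% is more than that. Reagent would become the limiting reagent, and I committed to maple, close under that ceiling.

The forecast gave 14.5% now, more than my 13.4%, maple as best, 25% after maple, less than the ceiling I stood close under, and 18% after elm, more than my plateau, holding that “Fresh catalyst helps under either reading”.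

The flask gave 12.9% at 12 h, 46.3% after maple, a gain of 33 points, and 13.8% after elm, so the choice was maple.

    starting material + free catalyst → catalyst intermediate A (k = 14.8 L mol⁻¹ min⁻¹, Ea = 47.0 kJ mol⁻¹)
    catalyst intermediate A ⇌ catalyst intermediate B (K = 0.870, k = 0.573 min⁻¹, Ea = 111 kJ mol⁻¹, ΔH = −65.0 kJ mol⁻¹)
    reagent + catalyst intermediate B ⇌ catalyst intermediate C (K = 5650 L mol⁻¹, k = 151 L mol⁻¹ min⁻¹, Ea = 69.0 kJ mol⁻¹, ΔH = −10.0 kJ mol⁻¹)
    catalyst intermediate C ⇌ catalyst intermediate D (K = 1.40, k = 0.705 min⁻¹, Ea = 97.0 kJ mol⁻¹, ΔH = −4.00 kJ mol⁻¹)
    catalyst intermediate D → free catalyst + target (k = 0.502 min⁻¹, Ea = 112 kJ mol⁻¹)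
    crystals ⇌ target, rate k6*(cs6 - [target]) while solid is left; crystals form when [target] > cs6 (solubility = 5.60 mM, k = 1.47 min⁻¹)
    free catalyst + impurity → spent catalyst A (k = 5540 L mol⁻¹ min⁻¹, Ea = 42.0 kJ mol⁻¹)
    catalyst intermediate A → spent catalyst B (k = 0.0202 min⁻¹, Ea = 117 kJ mol⁻¹)
    (constants at 90 °C)

At 720 min spent catalyst A held 80.0% of the catalyst charged. In this flask the turnover number put 71.4% behind maple, against reagent left for 37.1% of the starting material. For the neighbour charged with 12 mol% of free catalyst it reckons 114%, above the ceiling of 50.0%, and that flask stood at 48.8% of target with 2.3% of its reagent left at 720 min.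

The data come from a simulation from invented constants; scatter was added.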